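**Plan**

- Retrosynthesis: the acid is unmasked from its methyl ester and the carbinol from a silyl ether. The sp3–sp2 bond between the second side-chain CH2 and the (E)-alkene CH is then cut (Negishi coupling) into a west tetrahydropyranyl iodide and an east (E)-vinyl iodide.
- Enabling feature: ring carbon C2 carries both the ring oxygen O1 and the α-carbon of a 1,1-disubstituted acrylate. That pattern results when a hydroxyl adds to the near end of an allene while the central allene carbon is carbonylated. O1–C2 and the α-carbon–ester carbon bond are therefore cut together, leading back to an allenyl 1,4-diol, CO and methanol.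
- Forward order: Evans alkylation, reduction and Crabbé homologation give the allenyl diol. The only ring (tetrahydropyran O1, C2–C6) and the acrylate arise in one palladium-catalysed step. The east chain is joined afterwards and the two masking groups are removed.
- Stereochemistry: C5 comes from the (S)-4-benzyl-2-oxazolidinone auxiliary. C2 is set from C5 through a chair-like, diequatorial (2,5-trans) ring closure. The carbinol comes from D-glutamic acid (diazotisation with retention), and the (E)-alkene from syn-carboalumination of a terminal alkyne.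

Key step: step 5

Remark: ring atoms are numbered O1, C2 (acrylate-bearing), C3, C4, C5 (side-chain-bearing), C6; fleeting species (organopalladium species inside catalytic cycles, the diazonium ion and α-lactone of step 7) are described in the Why lines, whereas every species that builds up in the flask before it reacts on carries a number.

**West fragment**

Step 1
Reactants: 1 hex-5-ynoic acid; 2 (4S)-4-benzyl-1,3-oxazolidin-2-one
Product: 4 (4S)-4-benzyl-3-(hex-5-ynoyl)-1,3-oxazolidin-2-one, via pivalic mixed anhydride 3 (not isolated)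
Conditions: PivCl, Et3N, THF, −20 °C; then LiCl, 2, −20 °C→rt
Reagents that add atoms: none
Why: Mixed-anhydride N-acylation of an Evans auxiliary, in which the hindered pivaloyl carbonyl steers the LiCl-activated oxazolidinone to the hexynoyl carbonyl and the terminal alkyne is a spectator.

Step 2
Reactants: 4 (4S)-4-benzyl-3-(hex-5-ynoyl)-1,3-oxazolidin-2-one; 5 tert-butyl bromoacetate
Product: 7 tert-butyl (3R)-3-{[(4S)-4-benzyl-2-oxo-1,3-oxazolidin-3-yl]carbonyl}hept-6-ynoate, via sodium (Z)-enolate 6 (not isolated)
Conditions: NaN(SiMe3)2, THF, −78 °C; then 5, −78→−40 °C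
Reagents that add atoms: none
Why: Evans asymmetric alkylation, in which the chelated sodium (Z)-enolate is attacked by the reactive α-bromo ester on the face opposite the benzyl group, setting the future ring C5 stereocentre as (R) in 7, while the imide α-CH is deprotonated much faster than the alkyne C–H at −78 °C.

Step 3
Reactants: 7 tert-butyl (3R)-3-{[(4S)-4-benzyl-2-oxo-1,3-oxazolidin-3-yl]carbonyl}hept-6-ynoate
Product: 8 (2R)-2-(but-3-yn-1-yl)butane-1,4-diol
Conditions: LiAlH4, THF, 0 °C→rt; Fieser work-up
Reagents that add atoms: none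
Why: Hydride reduction with LiAlH4 cleaves the imide reductively (releasing the auxiliary) and reduces the tert-butyl ester, so both carbonyl arms become primary alcohols while the stereocentre and the isolated terminal alkyne are untouched.

Step 4
Reactants: 8 (2R)-2-(but-3-yn-1-yl)butane-1,4-diol
Product: 10 (2R)-2-(penta-3,4-dien-1-yl)butane-1,4-diol, via Mannich base 9 (not isolated)
Conditions: (CH2O)n, i-Pr2NH, CuBr, 1,4-dioxane, reflux
Reagents that add atoms: formaldehyde (as paraformaldehyde), C=O
Why: Crabbé homologation, in which a CuBr-mediated Mannich reaction gives the propargylic amine and a copper-assisted 1,5-hydride transfer from an isopropyl C–H then expels the imine and leaves the terminal allene, a sequence routinely run on free alkynols.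

Step 5
Reactants: 10 (2R)-2-(penta-3,4-dien-1-yl)butane-1,4-diol; 11 carbon monoxide; 12 methanol
Product: 13 methyl 2-[(2R,5R)-5-(2-hydroxyethyl)oxan-2-yl]prop-2-enoate
Conditions: PdCl2 (10 mol%), CuCl2 (3 equiv), CO (1 atm), MeOH, rt
Reagents that add atoms: none
Why: PdCl2 (divalent palladium) binds the allene as a π-complex, the C6–OH oxygen adds to the proximal allene carbon on the face away from the metal (O1–C2), the vinylpalladium species thus placed on the central carbon takes up CO, and methanolysis of the acylpalladium forms the α-carbon–ester carbon bond and releases zerovalent palladium, which CuCl2 reoxidises. The closest known reaction type is the palladium-catalysed cyclisation–methoxycarbonylation of hydroxy allenes to 2-(oxacycloalkyl)acrylates, used here for a six-membered ring. The tetrahydropyran closes in a 6-exo mode (exo-trig attack on the proximal allene carbon). C2 is set under substrate control by the C5 stereocentre: in the chair-like transition state the C5 hydroxyethyl arm and the palladium-bound allene should both sit equatorial, which leads to the 2,5-trans (2R,5R) isomer. The step needs the C6 hydroxyl to react in preference to the homologous hydroxyl and needs attack at the proximal instead of the central carbon; the first should follow because the other hydroxyl could only close a seven-membered ring, the second from the exo preference of oxypalladation, which leaves palladium on the central carbon.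

Step 6
Reactants: 13 methyl 2-[(2R,5R)-5-(2-hydroxyethyl)oxan-2-yl]prop-2-enoate
Product: 14 methyl 2-[(2R,5R)-5-(2-iodoethyl)oxan-2-yl]prop-2-enoate
Conditions: PPh3, I2, imidazole, CH2Cl2, 0 °C→rt (PPh3 and I2 premixed)
Reagents that add atoms: iodine, II
Why: Appel-type iodination, in which iodide displaces the alkoxyphosphonium of the primary alcohol by SN2, and premixing the phosphine with iodine keeps free PPh3 away from the acrylate.

**East fragment**

Step 7
Reactants: 15 D-glutamic acid
Product: 16 (2R)-5-oxooxolane-2-carboxylic acid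
Conditions: NaNO2, 2 M aq. HCl, 0 °C→rt
Reagents that add atoms: none
Why: Diazotisation of the α-amino acid with double inversion, in which the α-carboxylate displaces N2 to give an α-lactone that the γ-carboxyl opens, so the γ-lactone forms with net retention and the (R) centre of D-glutamic acid becomes the carbinol centre of the target.

Step 8
Reactants: 16 (2R)-5-oxooxolane-2-carboxylic acid; 17 5-bromo-2-methylpent-2-ene
Product: 20 (5R)-5-(5-methylhex-4-enoyl)oxolan-2-one, via acid chloride 18 (not isolated), via Grignard reagent 19 (not isolated)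
Conditions: (COCl)2, DMF (cat.), CH2Cl2, 0 °C→rt, evaporate; separately 17, Mg, THF; then Fe(acac)3 (3 mol%), THF, −78 °C
Reagents that add atoms: none
Why: Acid chloride formation followed by Fe(acac)3-catalysed acylation of the Grignard reagent, which at −78 °C should be far faster at the acid chloride than at the lactone or the ketone formed, so the ketone arises without disturbing the adjacent stereocentre.

Step 9
Reactants: 20 (5R)-5-(5-methylhex-4-enoyl)oxolan-2-one
Product: 21 (5R)-5-(6-methylhepta-1,5-dien-2-yl)oxolan-2-one
Conditions: Zn, CH2Br2, TiCl4, THF, −40→5 °C (reagent pre-formed); then 20, CH2Cl2, 0 °C→rt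
Reagents that add atoms: dibromomethane, BrCBr
Why: Takai–Lombardo methylenation, whose non-basic gem-dimetallic reagent converts ketones into 1,1-disubstituted alkenes in preference to lactones and without enolising the α-acyloxy stereocentre.

Step 10
Reactants: 21 (5R)-5-(6-methylhepta-1,5-dien-2-yl)oxolan-2-one
Product: 22 (5R)-5-(6-methylhepta-1,5-dien-2-yl)oxolan-2-ol (anomeric mixture)
Conditions: i-Bu2AlH, CH2Cl2, −78 °C; aq. potassium sodium tartrate
Reagents that add atoms: none
Why: Partial reduction of a γ-lactone with i-Bu2AlH at −78 °C stops at the lactol because the tetrahedral aluminium alkoxide survives until aqueous work-up.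

Step 11
Reactants: 22 (5R)-5-(6-methylhepta-1,5-dien-2-yl)oxolan-2-ol
Product: 24 (5R)-10-methyl-6-methylideneundec-9-en-1-yn-5-ol, via hydroxy aldehyde 23 (not isolated)
Conditions: dimethyl (1-diazo-2-oxopropyl)phosphonate, K2CO3, MeOH, 0 °C→rt
Reagents that add atoms: dimethyl (1-diazo-2-oxopropyl)phosphonate, CC(=O)C(=[N+]=[N-])P(=O)(OC)OC
Why: Ohira–Bestmann (Seyferth–Gilbert) homologation, in which the open-chain aldehyde in equilibrium with the lactol is trapped by the diazomethylphosphonate anion generated in situ, and loss of dimethyl phosphate and N2 with a 1,2-hydrogen shift gives the terminal alkyne under conditions too mild to affect the carbinol centre.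

Step 12
Reactants: 24 (5R)-10-methyl-6-methylideneundec-9-en-1-yn-5-ol
Product: 25 tert-butyl(dimethyl){[(5R)-10-methyl-6-methylideneundec-9-en-1-yn-5-yl]oxy}silane
Conditions: TBSCl, imidazole, DMF, rt
Reagents that add atoms: tert-butyl(chloro)dimethylsilane, CC(C)(C)[Si](C)(C)Cl
Why: Imidazole-promoted silylation of the secondary alcohol masks the only acidic proton before the organoaluminium and organozinc steps.

Step 13
Reactants: 25 tert-butyl(dimethyl){[(5R)-10-methyl-6-methylideneundec-9-en-1-yn-5-yl]oxy}silane
Product: 27 tert-butyl{[(1E,5R)-1-iodo-2,10-dimethyl-6-methylideneundeca-1,9-dien-5-yl]oxy}dimethylsilane, via alkenylalane 26 (not isolated)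
Conditions: AlMe3, Cp2ZrCl2 (0.3 equiv), CH2Cl2, 0 °C→rt; then I2, THF, −30→0 °C
Reagents that add atoms: trimethylaluminium, C[Al](C)C; iodine, II
Why: Negishi zirconium-catalysed carboalumination adds methyl and aluminium syn across the terminal alkyne with methyl on the internal carbon, and iodinolysis with retention gives the (E)-2-methyl-1-iodoalkene, the 1,1-di- and trisubstituted alkenes being far less reactive than the alkyne.

**Union and end game**

Step 14
Reactants: 14 methyl 2-[(2R,5R)-5-(2-iodoethyl)oxan-2-yl]prop-2-enoate; 27 tert-butyl{[(1E,5R)-1-iodo-2,10-dimethyl-6-methylideneundeca-1,9-dien-5-yl]oxy}dimethylsilane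
Product: 29 methyl 2-[(2R,5S)-5-[(3E,7R)-7-{[tert-butyl(dimethyl)silyl]oxy}-4,12-dimethyl-8-methylidenetrideca-3,11-dien-1-yl]oxan-2-yl]prop-2-enoate, via alkylzinc iodide 28 (not isolated)
Conditions: 14, Zn dust (activated with BrCH2CH2Br, Me3SiCl), LiCl, THF, 40 °C; then 27, Pd(PPh3)4 (5 mol%), THF, rt→45 °C
Reagents that add atoms: none
Why: Negishi sp3–sp2 cross-coupling, in which zinc insertion into the primary iodide gives an alkylzinc iodide that tolerates the ester and, without copper, should not add to the acrylate, and transmetalation to the alkenylpalladium iodide followed by reductive elimination keeps the (E) geometry (the C5 descriptor changes from R to S only because the side-chain priority drops).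

Step 15
Reactants: 29 methyl 2-[(2R,5S)-5-[(3E,7R)-7-{[tert-butyl(dimethyl)silyl]oxy}-4,12-dimethyl-8-methylidenetrideca-3,11-dien-1-yl]oxan-2-yl]prop-2-enoate
Product: 30 methyl 2-[(2R,5S)-5-[(3E,7R)-7-hydroxy-4,12-dimethyl-8-methylidenetrideca-3,11-dien-1-yl]oxan-2-yl]prop-2-enoate
Conditions: HF·pyridine, pyridine, THF, 0 °C→rt
Reagents that add atoms: none
Why: Fluoride-driven desilylation under buffered, non-basic conditions removes the silyl ether without exposing the acrylate to alkoxide or the allylic alcohol to strong acid.

Step 16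
Reactants: 30 methyl 2-[(2R,5S)-5-[(3E,7R)-7-hydroxy-4,12-dimethyl-8-methylidenetrideca-3,11-dien-1-yl]oxan-2-yl]prop-2-enoate
Product: 31 2-[(2R,5S)-5-[(3E,7R)-7-hydroxy-4,12-dimethyl-8-methylidenetrideca-3,11-dien-1-yl]oxan-2-yl]prop-2-enoic acid
Conditions: LiOH·H2O, THF/H2O (3:1), 0 °C→rt; then 0.5 M HCl to pH 3–4, 0 °C
Reagents that add atoms: lithium hydroxide, [Li+].[OH-]
Why: Saponification of the methyl ester in aqueous THF without an alcohol co-solvent (so no alkoxide is available for conjugate addition) followed by mild acidification should give the acid, and no stereocentre is α to the carboxyl, so none can epimerise.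

**Compound list**

1 | hex-5-ynoic acid | C#CCCCC(=O)O | starting material
2 | (4S)-4-benzyl-1,3-oxazolidin-2-one | O=C1N[C@@H](Cc2ccccc2)CO1 | starting material
3 | hex-5-ynoic pivalic anhydride | C#CCCCC(=O)OC(=O)C(C)(C)C | intermediate
4 | (4S)-4-benzyl-3-(hex-5-ynoyl)-1,3-oxazolidin-2-one | C#CCCCC(=O)N1[C@@H](Cc2ccccc2)COC1=O | intermediate
5 | tert-butyl bromoacetate | CC(C)(C)OC(=O)CBr | starting material
6 | sodium (1Z)-1-[(4S)-4-benzyl-2-oxo-1,3-oxazolidin-3-yl]hex-1-en-5-yn-1-olate | C#CCC/C=C(\[O-])N1[C@@H](Cc2ccccc2)COC1=O.[Na+] | intermediate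
7 | tert-butyl (3R)-3-{[(4S)-4-benzyl-2-oxo-1,3-oxazolidin-3-yl]carbonyl}hept-6-ynoate | C#CCC[C@H](CC(=O)OC(C)(C)C)C(=O)N1[C@@H](Cc2ccccc2)COC1=O | intermediate
8 | (2R)-2-(but-3-yn-1-yl)butane-1,4-diol | OCC[C@H](CO)CCC#C | intermediate
9 | (2R)-2-{5-[di(propan-2-yl)amino]pent-3-yn-1-yl}butane-1,4-diol | OCC[C@H](CO)CCC#CCN(C(C)C)C(C)C | intermediate
10 | (2R)-2-(penta-3,4-dien-1-yl)butane-1,4-diol | OCC[C@H](CO)CCC=C=C | intermediate
11 | carbon monoxide | [C-]#[O+] | starting material
12 | methanol | CO | starting material
13 | methyl 2-[(2R,5R)-5-(2-hydroxyethyl)oxan-2-yl]prop-2-enoate | OCC[C@H]1CC[C@H](C(=C)C(=O)OC)OC1 | intermediate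
14 | methyl 2-[(2R,5R)-5-(2-iodoethyl)oxan-2-yl]prop-2-enoate | ICC[C@H]1CC[C@H](C(=C)C(=O)OC)OC1 | intermediate
15 | D-glutamic acid | N[C@H](CCC(=O)O)C(=O)O | starting material
16 | (2R)-5-oxooxolane-2-carboxylic acid | O=C(O)[C@H]1CCC(=O)O1 | intermediate
17 | 5-bromo-2-methylpent-2-ene | CC(C)=CCCBr | starting material
18 | (2R)-5-oxooxolane-2-carbonyl chloride | O=C(Cl)[C@H]1CCC(=O)O1 | intermediate
19 | bromo(4-methylpent-3-en-1-yl)magnesium | CC(C)=CCC[Mg]Br | intermediate
20 | (5R)-5-(5-methylhex-4-enoyl)oxolan-2-one | CC(C)=CCCC(=O)[C@H]1CCC(=O)O1 | intermediate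
21 | (5R)-5-(6-methylhepta-1,5-dien-2-yl)oxolan-2-one | C=C(CCC=C(C)C)[C@H]1CCC(=O)O1 | intermediate
22 | (5R)-5-(6-methylhepta-1,5-dien-2-yl)oxolan-2-ol (anomeric mixture) | C=C(CCC=C(C)C)[C@H]1CCC(O)O1 | intermediate
23 | (4R)-4-hydroxy-9-methyl-5-methylidenedec-8-enal | C=C(CCC=C(C)C)[C@H](O)CCC=O | intermediate
24 | (5R)-10-methyl-6-methylideneundec-9-en-1-yn-5-ol | C=C(CCC=C(C)C)[C@H](O)CCC#C | intermediate
25 | tert-butyl(dimethyl){[(5R)-10-methyl-6-methylideneundec-9-en-1-yn-5-yl]oxy}silane | C=C(CCC=C(C)C)[C@H](O[Si](C)(C)C(C)(C)C)CCC#C | intermediate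
26 | [(1E,5R)-5-{[tert-butyl(dimethyl)silyl]oxy}-2,10-dimethyl-6-methylideneundeca-1,9-dien-1-yl]dimethylalumane | C=C(CCC=C(C)C)[C@H](O[Si](C)(C)C(C)(C)C)CC/C(C)=C/[Al](C)C | intermediate
27 | tert-butyl{[(1E,5R)-1-iodo-2,10-dimethyl-6-methylideneundeca-1,9-dien-5-yl]oxy}dimethylsilane | C=C(CCC=C(C)C)[C@H](O[Si](C)(C)C(C)(C)C)CC/C(C)=C/I | intermediate
28 | iodo{2-[(3R,6R)-6-(3-methoxy-3-oxoprop-1-en-2-yl)oxan-3-yl]ethyl}zinc | I[Zn]CC[C@H]1CC[C@H](C(=C)C(=O)OC)OC1 | intermediate
29 | methyl 2-[(2R,5S)-5-[(3E,7R)-7-{[tert-butyl(dimethyl)silyl]oxy}-4,12-dimethyl-8-methylidenetrideca-3,11-dien-1-yl]oxan-2-yl]prop-2-enoate | C=C(CCC=C(C)C)[C@H](O[Si](C)(C)C(C)(C)C)CC/C(C)=C/CC[C@H]1CC[C@H](C(=C)C(=O)OC)OC1 | intermediate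
30 | methyl 2-[(2R,5S)-5-[(3E,7R)-7-hydroxy-4,12-dimethyl-8-methylidenetrideca-3,11-dien-1-yl]oxan-2-yl]prop-2-enoate | C=C(CCC=C(C)C)[C@H](O)CC/C(C)=C/CC[C@H]1CC[C@H](C(=C)C(=O)OC)OC1 | intermediate
31 | 2-[(2R,5S)-5-[(3E,7R)-7-hydroxy-4,12-dimethyl-8-methylidenetrideca-3,11-dien-1-yl]oxan-2-yl]prop-2-enoic acid | C=C(CCC=C(C)C)[C@H](O)CC/C(C)=C/CC[C@H]1CC[C@H](C(=C)C(=O)O)OC1 | target

**Step count and risks**

Total step count: 16 (west fragment steps 1–6, east fragment steps 7–13, union and end game steps 14–16).
Longest linear sequence: 10 steps (steps 7–13 and 14–16, from D-glutamic acid); the west branch needs 9 steps from hex-5-ynoic acid.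

Steps most likely to fail:

1. Step 5. The six-membered closure may be slow enough for intermolecular methoxypalladation of the allene to compete. The 2,5-trans preference may also be eroded, because an axial substituent at C5 of a tetrahydropyran is only weakly penalised, and the hydrogen chloride that builds up may attack the allene. The fallback sets out from allenyl diol 10 and forms the same two bonds in two separate known operations. Iodoetherification with N-iodosuccinimide in CH2Cl2 at 0 °C should close the same ring (O1–C2, 6-exo, same chair-like preference) and leave iodine on the former central allene carbon, giving 2-[(3R,6R)-6-(1-iodoethenyl)oxan-3-yl]ethan-1-ol F1. Palladium-catalysed methoxycarbonylation of this vinyl iodide (PdCl2(PPh3)2, CO, MeOH, Et3N, 50 °C) would then install the ester carbon and come back to the route at hydroxy ester 13.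

2. Step 14. Zinc insertion next to an acrylate may be diverted by radical addition to the electron-poor alkene, and the alkylpalladium intermediate may undergo β-hydride elimination or homocoupling. The fallback sets out from vinyl iodide 27 and iodide 14 with the polarity reversed. Iodine–lithium exchange on 27 (t-BuLi, Et2O, −78 °C) would give [(1E,5R)-5-{[tert-butyl(dimethyl)silyl]oxy}-2,10-dimethyl-6-methylideneundeca-1,9-dien-1-yl]lithium F2, and ZnCl2 would convert it into chloro[(1E,5R)-5-{[tert-butyl(dimethyl)silyl]oxy}-2,10-dimethyl-6-methylideneundeca-1,9-dien-1-yl]zinc F3. This alkenylzinc would be coupled with the unactivated primary iodide 14 under conditions developed for alkyl electrophiles (Pd2(dba)3, tricyclopentylphosphine, N-methylimidazole, THF/NMP, 80 °C), coming back to the route at coupled ester 29.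

3. Step 8. The Grignard reagent may add a second time to the ketone or open the lactone, and the α-acyloxy acid chloride may lose configurational purity through ketene formation. The fallback sets out from lactone acid 16. Thioesterification (EtSH, DCC, DMAP (cat.), CH2Cl2) would give S-ethyl (2R)-5-oxooxolane-2-carbothioate F4, and zinc insertion into bromide 17 (Zn, LiCl, THF, 50 °C) would give bromo(4-methylpent-3-en-1-yl)zinc F5. Fukuyama coupling of the two (PdCl2(PPh3)2, THF/toluene, rt) is selective for the thioester and would come back to the route at ketone 20.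

**Further compounds**

F1 | step 5 | 2-[(3R,6R)-6-(1-iodoethenyl)oxan-3-yl]ethan-1-ol | OCC[C@H]1CC[C@H](C(=C)I)OC1
F2 | step 14 | [(1E,5R)-5-{[tert-butyl(dimethyl)silyl]oxy}-2,10-dimethyl-6-methylideneundeca-1,9-dien-1-yl]lithium | C=C(CCC=C(C)C)[C@H](O[Si](C)(C)C(C)(C)C)CC/C(C)=C/[Li]
F3 | step 14 | chloro[(1E,5R)-5-{[tert-butyl(dimethyl)silyl]oxy}-2,10-dimethyl-6-methylideneundeca-1,9-dien-1-yl]zinc | C=C(CCC=C(C)C)[C@H](O[Si](C)(C)C(C)(C)C)CC/C(C)=C/[Zn]Cl
F4 | step 8 | S-ethyl (2R)-5-oxooxolane-2-carbothioate | CCSC(=O)[C@H]1CCC(=O)O1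
F5 | step 8 | bromo(4-methylpent-3-en-1-yl)zinc | CC(C)=CCC[Zn]Br
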